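Ring C is opened at C3–C4 and O1–C2: ring A then arrives as a salicylaldehyde (phenol oxygen = O1, formyl carbon = C4) and C2, C3 and ring B as a cinnamaldehyde whose own formyl carbon is a traceless handle on C3. In one operation a chiral amine joins the halves: oxa-Michael addition forms O1–C2 and sets C2, then the enamine carbon C3 of the resulting open-chain aryl ether attacks C4 and closes ring C. The step exploits the ortho relationship of O1 and C4 on ring A and the C3 carbinol, which is stored as that formyl group, unveiled by Baeyer–Villiger excision and set cis by hydride; the lone 7-phenol is then galloylated before hydrogenolysis.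

Key step: step 4

Assumption: the sense of induction in step 4 is taken from the usual face-shielding model of diarylprolinol silyl ether iminium ions; should the opposite sense be found, the mirror-image amine would be used.

Step 1
Reactants: 1 2,4,6-trihydroxybenzaldehyde
Product: 2 2,6-dihydroxy-4-(methoxymethoxy)benzaldehyde
Conditions: MOMCl (1.0 equiv), i-Pr2NEt, THF, 0 °C
Reagents that add atoms: chloromethyl methyl ether (MOMCl), COCCl
Why: O-alkylation (Williamson type) of the most acidic phenol; 4-OH is para to the formyl group and the only hydroxyl not hydrogen-bonded to it, so one equivalent of MOMCl should react there.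

Step 2
Reactants: 2 2,6-dihydroxy-4-(methoxymethoxy)benzaldehyde
Product: 3 2-(benzyloxy)-6-hydroxy-4-(methoxymethoxy)benzaldehyde
Conditions: BnBr (1.05 equiv), K2CO3, DMF, rt
Reagents that add atoms: benzyl bromide, BrCc1ccccc1
Why: Williamson ether synthesis; the two hydroxyls are equivalent, and after the first benzylation the remaining one is locked in a hydrogen bond to the formyl group, which should hold the reaction at the monoether.

Step 3
Reactants: 4 3,4,5-tris(benzyloxy)benzaldehyde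
Product: 5 (E)-3-[3,4,5-tris(benzyloxy)phenyl]prop-2-enal
Conditions: Ph3P=CHCHO, toluene, 90 °C
Reagents that add atoms: (triphenylphosphoranylidene)acetaldehyde, O=CC=P(c1ccccc1)(c1ccccc1)c1ccccc1
Why: Wittig olefination with a stabilised formyl ylide, which should give the E-enal.

Step 4
Reactants: 3 2-(benzyloxy)-6-hydroxy-4-(methoxymethoxy)benzaldehyde; 5 (E)-3-[3,4,5-tris(benzyloxy)phenyl]prop-2-enal
Product: 7 (2R)-5-(benzyloxy)-7-(methoxymethoxy)-2-[3,4,5-tris(benzyloxy)phenyl]-2H-chromene-3-carbaldehyde, via oxa-Michael enamine 6 (not isolated)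
Conditions: (S)-2-[diphenyl(trimethylsilyloxy)methyl]pyrrolidine (20 mol %), 2-nitrobenzoic acid (20 mol %), 4 Å MS, toluene, rt
Reagents that add atoms: none
Why: Domino oxa-Michael/aldol condensation under iminium–enamine catalysis, the known reaction of salicylaldehydes with cinnamaldehydes and diarylprolinol silyl ethers: the amine turns 5 into an E-iminium ion, the free phenol oxygen of 3 (O1) adds to its β-carbon (C2) to give enamine 6, the enamine α-carbon (C3) adds to the ortho formyl carbon (C4), and loss of water with hydrolysis of the conjugated iminium ion releases 7 and the amine. Ring C, the only ring formed, is closed by the C3–C4 bond in a 6-exo-trig (enol-exo) aldol addition. The one new stereocenter, C2, is set by the catalyst, whose diphenyl(silyloxy)methyl group shields one face of the s-trans E-iminium ion so that O1 adds to the open face; by this model the (S)-amine gives 2R in 7 (the same carbon is S by CIP priorities in 6, with no change in space). The step needs the irreversible aldol–dehydration to outrun the reversible oxa-Michael addition, which the acid co-catalyst and the sieves serve, and it needs attack by one phenol only, which 3 secures because O5 and O7 are capped and only the adduct of the ortho phenol can cyclise. After dehydration the formyl group sits on the central carbon of the C2–C3–C4 allyl unit, so C2–H is not acidified and the configuration should hold.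

Step 5
Reactants: 7 (2R)-5-(benzyloxy)-7-(methoxymethoxy)-2-[3,4,5-tris(benzyloxy)phenyl]-2H-chromene-3-carbaldehyde
Product: 9 (2R)-5-(benzyloxy)-7-(methoxymethoxy)-2-[3,4,5-tris(benzyloxy)phenyl]chroman-3-one, via enol formate 8 (not isolated)
Conditions: mCPBA (1.2 equiv), NaHCO3, CH2Cl2, 0 °C; then KHCO3 (cat.), MeOH, 0 °C
Reagents that add atoms: 3-chloroperbenzoic acid (mCPBA), O=C(OO)c1cccc(Cl)c1
Why: Baeyer–Villiger oxidation of an α,β-unsaturated aldehyde, in which the electron-rich alkenyl carbon C3 of the Criegee adduct migrates to oxygen to give enol formate 8; mild methanolysis should then free the C3 enol, which is protonated at C4 to ketone 9 without touching C2.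

Step 6
Reactants: 9 (2R)-5-(benzyloxy)-7-(methoxymethoxy)-2-[3,4,5-tris(benzyloxy)phenyl]chroman-3-one
Product: 10 (2R,3R)-5-(benzyloxy)-7-(methoxymethoxy)-2-[3,4,5-tris(benzyloxy)phenyl]chroman-3-ol
Conditions: LiBH(s-Bu)3 (L-Selectride), THF, −78 °C; then H2O
Reagents that add atoms: none
Why: Diastereoselective ketone reduction with a bulky hydride, which should attack C3 from the face opposite the C2 aryl group and so place the new hydroxyl cis to it (3R), the known outcome for protected flavan-3-ones.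

Step 7
Reactants: 10 (2R,3R)-5-(benzyloxy)-7-(methoxymethoxy)-2-[3,4,5-tris(benzyloxy)phenyl]chroman-3-ol
Product: 11 (2R,3R)-5-(benzyloxy)-2-[3,4,5-tris(benzyloxy)phenyl]chromane-3,7-diol
Conditions: ZnBr2, n-PrSH, CH2Cl2, 0 °C
Reagents that add atoms: none
Why: Lewis-acid-assisted cleavage of the aryl MOM acetal with thiol capture of the methoxymethyl cation, which should keep the electron-rich ring A from being alkylated and leave the benzyl ethers and the C3 alcohol alone.

Step 8
Reactants: 12 3,4,5-tris(benzyloxy)benzoic acid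
Product: 13 3,4,5-tris(benzyloxy)benzoyl chloride
Conditions: (COCl)2, DMF (cat.), CH2Cl2, 0 °C to rt; evaporate
Reagents that add atoms: oxalyl chloride, O=C(Cl)C(=O)Cl
Why: Acid chloride formation through the chloroiminium (Vilsmeier-type) species.

Step 9
Reactants: 11 (2R,3R)-5-(benzyloxy)-2-[3,4,5-tris(benzyloxy)phenyl]chromane-3,7-diol; 13 3,4,5-tris(benzyloxy)benzoyl chloride
Product: 14 (2R,3R)-5-(benzyloxy)-3-hydroxy-2-[3,4,5-tris(benzyloxy)phenyl]chroman-7-yl 3,4,5-tris(benzyloxy)benzoate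
Conditions: 13 (1.05 equiv), Et3N, CH2Cl2, −20 to 0 °C (no DMAP)
Reagents that add atoms: none
Why: Chemoselective acylation (Schotten–Baumann type), in which the phenol at C7 as its ammonium phenoxide is far more nucleophilic than the axial, hindered C3 secondary alcohol, so one equivalent of 13 should acylate O7 only.

Step 10
Reactants: 14 (2R,3R)-5-(benzyloxy)-3-hydroxy-2-[3,4,5-tris(benzyloxy)phenyl]chroman-7-yl 3,4,5-tris(benzyloxy)benzoate
Product: 15 epigallocatechin 7-O-gallate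
Conditions: H2 (1 atm), Pd(OH)2/C, THF/MeOH, rt
Reagents that add atoms: none
Why: Hydrogenolysis of all seven benzyl ethers under neutral conditions, which should leave the aryl ester, the C2–O1 ether and both stereocenters untouched.

Compound list

1 | 2,4,6-trihydroxybenzaldehyde | O=Cc1c(O)cc(O)cc1O | starting material
2 | 2,6-dihydroxy-4-(methoxymethoxy)benzaldehyde | COCOc1cc(O)c(C=O)c(O)c1 | intermediate
3 | 2-(benzyloxy)-6-hydroxy-4-(methoxymethoxy)benzaldehyde | COCOc1cc(O)c(C=O)c(OCc2ccccc2)c1 | intermediate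
4 | 3,4,5-tris(benzyloxy)benzaldehyde | O=Cc1cc(OCc2ccccc2)c(OCc2ccccc2)c(OCc2ccccc2)c1 | starting material
5 | (E)-3-[3,4,5-tris(benzyloxy)phenyl]prop-2-enal | O=C/C=C/c1cc(OCc2ccccc2)c(OCc2ccccc2)c(OCc2ccccc2)c1 | intermediate
6 | (E)-enamine of (3S)-3-[3-(benzyloxy)-2-formyl-5-(methoxymethoxy)phenoxy]-3-[3,4,5-tris(benzyloxy)phenyl]propanal with (S)-2-[diphenyl(trimethylsilyloxy)methyl]pyrrolidine (not isolated) | O=Cc1c(OCc2ccccc2)cc(OCOC)cc1O[C@H](c1cc(OCc2ccccc2)c(OCc2ccccc2)c(OCc2ccccc2)c1)/C=C/N1CCC[C@H]1C(c1ccccc1)(c1ccccc1)O[Si](C)(C)C | intermediate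
7 | (2R)-5-(benzyloxy)-7-(methoxymethoxy)-2-[3,4,5-tris(benzyloxy)phenyl]-2H-chromene-3-carbaldehyde | COCOc1cc(OCc3ccccc3)c2c(c1)O[C@H](c1cc(OCc3ccccc3)c(OCc3ccccc3)c(OCc3ccccc3)c1)C(C=O)=C2 | intermediate
8 | (2R)-5-(benzyloxy)-7-(methoxymethoxy)-2-[3,4,5-tris(benzyloxy)phenyl]-2H-chromen-3-yl formate (not isolated) | COCOc1cc(OCc3ccccc3)c2c(c1)O[C@H](c1cc(OCc3ccccc3)c(OCc3ccccc3)c(OCc3ccccc3)c1)C(OC=O)=C2 | intermediate
9 | (2R)-5-(benzyloxy)-7-(methoxymethoxy)-2-[3,4,5-tris(benzyloxy)phenyl]chroman-3-one | COCOc1cc(OCc3ccccc3)c2c(c1)O[C@H](c1cc(OCc3ccccc3)c(OCc3ccccc3)c(OCc3ccccc3)c1)C(=O)C2 | intermediate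
10 | (2R,3R)-5-(benzyloxy)-7-(methoxymethoxy)-2-[3,4,5-tris(benzyloxy)phenyl]chroman-3-ol | COCOc1cc(OCc3ccccc3)c2c(c1)O[C@H](c1cc(OCc3ccccc3)c(OCc3ccccc3)c(OCc3ccccc3)c1)[C@H](O)C2 | intermediate
11 | (2R,3R)-5-(benzyloxy)-2-[3,4,5-tris(benzyloxy)phenyl]chromane-3,7-diol | Oc1cc(OCc3ccccc3)c2c(c1)O[C@H](c1cc(OCc3ccccc3)c(OCc3ccccc3)c(OCc3ccccc3)c1)[C@H](O)C2 | intermediate
12 | 3,4,5-tris(benzyloxy)benzoic acid | OC(=O)c1cc(OCc2ccccc2)c(OCc2ccccc2)c(OCc2ccccc2)c1 | starting material
13 | 3,4,5-tris(benzyloxy)benzoyl chloride | O=C(Cl)c1cc(OCc2ccccc2)c(OCc2ccccc2)c(OCc2ccccc2)c1 | intermediate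
14 | (2R,3R)-5-(benzyloxy)-3-hydroxy-2-[3,4,5-tris(benzyloxy)phenyl]chroman-7-yl 3,4,5-tris(benzyloxy)benzoate | O=C(Oc1cc(OCc3ccccc3)c2c(c1)O[C@H](c1cc(OCc3ccccc3)c(OCc3ccccc3)c(OCc3ccccc3)c1)[C@H](O)C2)c1cc(OCc2ccccc2)c(OCc2ccccc2)c(OCc2ccccc2)c1 | intermediate
15 | epigallocatechin 7-O-gallate, (2R,3R)-3,5-dihydroxy-2-(3,4,5-trihydroxyphenyl)chroman-7-yl 3,4,5-trihydroxybenzoate | O=C(Oc1cc(O)c2c(c1)O[C@H](c1cc(O)c(O)c(O)c1)[C@H](O)C2)c1cc(O)c(O)c(O)c1 | target

Total step count: 10. Longest linear sequence: 8 steps (steps 1, 2, 4, 5, 6, 7, 9, 10).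

Steps most likely to fail

Step 4. What may go wrong: the aldol closure onto the chelated, strongly deactivated aldehyde of the electron-rich ring A may be slow, so that the reversible oxa-Michael addition erodes the enantiomeric purity or the reaction stalls (a modest enantiomeric excess could be raised by recrystallising 7 or 10). The fallback uses known chemistry, still closes ring C through C3–C4 (now by olefin metathesis), sets out from 3 with 5 as partner, and returns at 9. Wittig methylenation of 3 (Ph3P=CH2 in excess, THF) would give 3-(benzyloxy)-2-ethenyl-5-(methoxymethoxy)phenol F1. Reduction of 5 (NaBH4, MeOH/THF, 0 °C) would give (E)-3-[3,4,5-tris(benzyloxy)phenyl]prop-2-en-1-ol F2, and methyl chloroformate/pyridine would turn it into methyl (E)-3-[3,4,5-tris(benzyloxy)phenyl]prop-2-en-1-yl carbonate F3. Enantioselective allylic etherification of the lithium phenoxide of F1 with F3 ([Ir(cod)Cl]2, chiral phosphoramidite ligand, THF) should give the branched ether 1-(benzyloxy)-2-ethenyl-5-(methoxymethoxy)-3-{[(1S)-1-[3,4,5-tris(benzyloxy)phenyl]prop-2-en-1-yl]oxy}benzene F4. Ring-closing metathesis (second-generation Grubbs catalyst, CH2Cl2, 40 °C) would give (2S)-5-(benzyloxy)-7-(methoxymethoxy)-2-[3,4,5-tris(benzyloxy)phenyl]-2H-chromene F5 (S only through a change of CIP priorities). Hydroboration–oxidation (BH3·THF; then NaOH, H2O2) anti to the aryl group would give the 2,3-trans alcohol (2R,3S)-5-(benzyloxy)-7-(methoxymethoxy)-2-[3,4,5-tris(benzyloxy)phenyl]chroman-3-ol F6, and Dess–Martin oxidation would give ketone 9.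

Step 5. What may go wrong: over-oxidation by the peracid (epoxidation of the enol formate, attack on the electron-rich rings) or enolisation of the ketone toward C2 during formate cleavage. The fallback avoids the peracid, sets out from 7 and returns at 9. Pinnick oxidation (NaClO2, NaH2PO4, 2-methyl-2-butene, t-BuOH/H2O) would give (2R)-5-(benzyloxy)-7-(methoxymethoxy)-2-[3,4,5-tris(benzyloxy)phenyl]-2H-chromene-3-carboxylic acid F7. Diphenylphosphoryl azide/Et3N in toluene would give the acyl azide (2R)-5-(benzyloxy)-7-(methoxymethoxy)-2-[3,4,5-tris(benzyloxy)phenyl]-2H-chromene-3-carbonyl azide F8, and Curtius rearrangement at 80 °C would give the vinyl isocyanate (2R)-5-(benzyloxy)-3-isocyanato-7-(methoxymethoxy)-2-[3,4,5-tris(benzyloxy)phenyl]-2H-chromene F9. Brief hydrolysis with dilute aqueous HCl in THF at 0 °C (carbamic acid, enamine, ketone) would then give 9.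

Step 9. What may go wrong: loss of chemoselectivity, with acylation of the C3 hydroxyl beside the phenol. The fallback masks the C3 hydroxyl, sets out from 10 and returns at 14. Silylation (TBSOTf, 2,6-lutidine, CH2Cl2) would give tert-butyl{[(2R,3R)-5-(benzyloxy)-7-(methoxymethoxy)-2-[3,4,5-tris(benzyloxy)phenyl]chroman-3-yl]oxy}dimethylsilane F10. MOM cleavage as in step 7 would give (2R,3R)-5-(benzyloxy)-3-[(tert-butyldimethylsilyl)oxy]-2-[3,4,5-tris(benzyloxy)phenyl]chroman-7-ol F11. Acylation with 13 (Et3N, DMAP, CH2Cl2) would give (2R,3R)-5-(benzyloxy)-3-[(tert-butyldimethylsilyl)oxy]-2-[3,4,5-tris(benzyloxy)phenyl]chroman-7-yl 3,4,5-tris(benzyloxy)benzoate F12, and HF·pyridine in THF would remove the silyl group to give 14.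

Further compounds

F1 | step 4 | 3-(benzyloxy)-2-ethenyl-5-(methoxymethoxy)phenol | C=Cc1c(O)cc(OCOC)cc1OCc1ccccc1
F2 | step 4 | (E)-3-[3,4,5-tris(benzyloxy)phenyl]prop-2-en-1-ol | OC/C=C/c1cc(OCc2ccccc2)c(OCc2ccccc2)c(OCc2ccccc2)c1
F3 | step 4 | methyl (E)-3-[3,4,5-tris(benzyloxy)phenyl]prop-2-en-1-yl carbonate | COC(=O)OC/C=C/c1cc(OCc2ccccc2)c(OCc2ccccc2)c(OCc2ccccc2)c1
F4 | step 4 | 1-(benzyloxy)-2-ethenyl-5-(methoxymethoxy)-3-{[(1S)-1-[3,4,5-tris(benzyloxy)phenyl]prop-2-en-1-yl]oxy}benzene | C=Cc1c(OCc2ccccc2)cc(OCOC)cc1O[C@H](c1cc(OCc2ccccc2)c(OCc2ccccc2)c(OCc2ccccc2)c1)C=C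
F5 | step 4 | (2S)-5-(benzyloxy)-7-(methoxymethoxy)-2-[3,4,5-tris(benzyloxy)phenyl]-2H-chromene | COCOc1cc(OCc3ccccc3)c2c(c1)O[C@H](c1cc(OCc3ccccc3)c(OCc3ccccc3)c(OCc3ccccc3)c1)C=C2
F6 | step 4 | (2R,3S)-5-(benzyloxy)-7-(methoxymethoxy)-2-[3,4,5-tris(benzyloxy)phenyl]chroman-3-ol | COCOc1cc(OCc3ccccc3)c2c(c1)O[C@H](c1cc(OCc3ccccc3)c(OCc3ccccc3)c(OCc3ccccc3)c1)[C@@H](O)C2
F7 | step 5 | (2R)-5-(benzyloxy)-7-(methoxymethoxy)-2-[3,4,5-tris(benzyloxy)phenyl]-2H-chromene-3-carboxylic acid | COCOc1cc(OCc3ccccc3)c2c(c1)O[C@H](c1cc(OCc3ccccc3)c(OCc3ccccc3)c(OCc3ccccc3)c1)C(C(=O)O)=C2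
F8 | step 5 | (2R)-5-(benzyloxy)-7-(methoxymethoxy)-2-[3,4,5-tris(benzyloxy)phenyl]-2H-chromene-3-carbonyl azide | COCOc1cc(OCc3ccccc3)c2c(c1)O[C@H](c1cc(OCc3ccccc3)c(OCc3ccccc3)c(OCc3ccccc3)c1)C(C(=O)N=[N+]=[N-])=C2
F9 | step 5 | (2R)-5-(benzyloxy)-3-isocyanato-7-(methoxymethoxy)-2-[3,4,5-tris(benzyloxy)phenyl]-2H-chromene | COCOc1cc(OCc3ccccc3)c2c(c1)O[C@H](c1cc(OCc3ccccc3)c(OCc3ccccc3)c(OCc3ccccc3)c1)C(N=C=O)=C2
F10 | step 9 | tert-butyl{[(2R,3R)-5-(benzyloxy)-7-(methoxymethoxy)-2-[3,4,5-tris(benzyloxy)phenyl]chroman-3-yl]oxy}dimethylsilane | COCOc1cc(OCc3ccccc3)c2c(c1)O[C@H](c1cc(OCc3ccccc3)c(OCc3ccccc3)c(OCc3ccccc3)c1)[C@H](O[Si](C)(C)C(C)(C)C)C2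
F11 | step 9 | (2R,3R)-5-(benzyloxy)-3-[(tert-butyldimethylsilyl)oxy]-2-[3,4,5-tris(benzyloxy)phenyl]chroman-7-ol | Oc1cc(OCc3ccccc3)c2c(c1)O[C@H](c1cc(OCc3ccccc3)c(OCc3ccccc3)c(OCc3ccccc3)c1)[C@H](O[Si](C)(C)C(C)(C)C)C2
F12 | step 9 | (2R,3R)-5-(benzyloxy)-3-[(tert-butyldimethylsilyl)oxy]-2-[3,4,5-tris(benzyloxy)phenyl]chroman-7-yl 3,4,5-tris(benzyloxy)benzoate | O=C(Oc1cc(OCc3ccccc3)c2c(c1)O[C@H](c1cc(OCc3ccccc3)c(OCc3ccccc3)c(OCc3ccccc3)c1)[C@H](O[Si](C)(C)C(C)(C)C)C2)c1cc(OCc2ccccc2)c(OCc2ccccc2)c(OCc2ccccc2)c1
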